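**Plan**

- Retrosynthetic cuts: first the two ester C–O bonds (aryl O–isobutyryl and allylic O–benzoyl), then the C–C bond between the aryl-bearing vinyl carbon and the CH2O carbon, then that vinyl carbon back to the carbonyl of an acetophenone (through its sulfonylhydrazone), and last the aryl–acetyl bond to 2-methylhydroquinone.
- Enabling feature: in the unit CH2=C(Ar)–CH2–O the oxygenated CH2 sits on the alkene carbon that also carries the benzene ring, and the other alkene carbon is an unsubstituted CH2. That ring-bearing sp2 carbon can therefore act as a 1-arylvinyl anion toward formaldehyde, and such an anion is available from a methyl ketone.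
- Forward order: acetylate the hydroquinone para to its methyl group; tell the two phenols apart by the hydrogen bond to the acetyl group (free OH to a TIPS ether, chelated OH to a MOM ether); form the trisylhydrazone; generate the vinyllithium and add it to formaldehyde; benzoylate; exchange MOM for isobutyryl; desilylate.
- No ring is formed at any stage (the benzene ring is bought). The target has no stereocentre and a terminal alkene, so no stereochemistry has to be set; the E geometry of the hydrazone only places N–Li next to the methyl group.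

Key step: step 5

Assumption: monomeric formaldehyde, cracked from dry paraformaldehyde in a side flask and swept in with nitrogen, is counted as a purchased starting material.

**Route**

Step 1
Reactants: 1 2-methylhydroquinone
Product: 3 1-(2,5-dihydroxy-4-methylphenyl)ethanone, via difluoroboron chelate 2 (not isolated)
Conditions: AcOH, BF3·OEt2, 90 °C; then H2O–EtOH, reflux
Reagents that add atoms: acetic acid, CC(=O)O
Why: Friedel–Crafts (Fries-type) C-acetylation of an electron-rich hydroquinone should go to the ring position para to the methyl group and ortho to a hydroxyl, the least hindered doubly activated site, and the ketone is held as its O–BF2 chelate 2 until hydrolysis.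

Step 2
Reactants: 3 1-(2,5-dihydroxy-4-methylphenyl)ethanone
Product: 4 1-[2-hydroxy-4-methyl-5-(triisopropylsilyloxy)phenyl]ethanone
Conditions: TIPSCl, imidazole, DMF, 0 °C → rt
Reagents that add atoms: chlorotriisopropylsilane (TIPSCl), CC(C)[Si](Cl)(C(C)C)C(C)C
Why: Chemoselective silyl ether formation; the 2-OH is tied up in a hydrogen bond to the acetyl carbonyl and deactivated by it, so the bulky silyl chloride should take only the free 5-OH.

Step 3
Reactants: 4 1-[2-hydroxy-4-methyl-5-(triisopropylsilyloxy)phenyl]ethanone
Product: 6 1-[2-(methoxymethoxy)-4-methyl-5-(triisopropylsilyloxy)phenyl]ethanone, via sodium phenoxide 5 (not isolated)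
Conditions: NaH (1.1 equiv), THF–DMF, 0 °C; then MOMCl, 0 °C → rt
Reagents that add atoms: chloromethyl methyl ether (MOMCl), COCCl
Why: Williamson-type O-alkylation; stoichiometric NaH breaks the chelate and phenoxide 5 is captured by the reactive α-chloro ether, while the hindered aryl TIPS ether should neither migrate nor cleave.

Step 4
Reactants: 6 1-[2-(methoxymethoxy)-4-methyl-5-(triisopropylsilyloxy)phenyl]ethanone; 7 2,4,6-triisopropylbenzenesulfonyl hydrazide
Product: 8 N′-{(1E)-1-[2-(methoxymethoxy)-4-methyl-5-(triisopropylsilyloxy)phenyl]ethylidene}-2,4,6-triisopropylbenzenesulfonohydrazide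
Conditions: PPTS (cat.), THF, 4 Å molecular sieves, rt
Reagents that add atoms: none
Why: Acid-catalysed hydrazone formation from a ketone and a sulfonylhydrazide; the weak acid at room temperature spares the MOM acetal and the heat-sensitive hydrazide, and the E isomer (N–H syn to methyl, anti to the aryl group) is expected on steric grounds.

Step 5
Reactants: 8 the E-trisylhydrazone; 9 formaldehyde
Product: 12 2-[2-(methoxymethoxy)-4-methyl-5-(triisopropylsilyloxy)phenyl]prop-2-en-1-ol, via dilithiated hydrazone 10 (not isolated), via 1-arylvinyllithium 11 (not isolated)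
Conditions: n-BuLi (2.05 equiv), THF, −78 °C; 0 °C until N2 evolution stops; CH2O (gas, N2 stream), −20 °C → rt; aq. NH4Cl
Reagents that add atoms: none
Why: n-BuLi first removes the sulfonamide N–H and then, guided by the lithiated nitrogen lying syn to it in the E-hydrazone, a methyl hydrogen (the only α-hydrogens available) to give dianion 10; on warming, 10 expels the arenesulfinate and then N2 to leave 1-arylvinyllithium 11, whose carbanionic carbon adds to formaldehyde and so makes the bond between the aryl-bearing vinyl carbon and the CH2O carbon. The closest known reaction type is the Shapiro reaction of a trisylhydrazone with electrophilic trapping of the vinyllithium, for which formaldehyde is an established electrophile giving 2-substituted allylic alcohols. No ring is closed and no stereocentre is formed. The step needs deprotonation at the hydrazone methyl and not on a ring, and a vinyllithium that survives until it is trapped: the trisyl group has no ortho hydrogens and lets the dianion fragment at about 0 °C, just two equivalents of base are consumed at −78 °C before warming, and the only ring C–H ortho to the MOM ether is flanked by the methyl group. The ortho MOM oxygens can chelate lithium in 11, the silyl ether sits meta to the carbanion so that no oxygen-to-carbon silyl shift is possible, and no carbonyl group is present at this stage.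

Step 6
Reactants: 12 2-[2-(methoxymethoxy)-4-methyl-5-(triisopropylsilyloxy)phenyl]prop-2-en-1-ol
Product: 13 2-[2-(methoxymethoxy)-4-methyl-5-(triisopropylsilyloxy)phenyl]prop-2-en-1-yl benzoate
Conditions: BzCl, pyridine, DMAP (cat.), CH2Cl2, 0 °C → rt
Reagents that add atoms: benzoyl chloride, O=C(Cl)c1ccccc1
Why: DMAP-catalysed esterification of an unhindered primary allylic alcohol with an acid chloride; no other free hydroxyl is present.

Step 7
Reactants: 13 2-[2-(methoxymethoxy)-4-methyl-5-(triisopropylsilyloxy)phenyl]prop-2-en-1-yl benzoate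
Product: 15 2-[2-hydroxy-4-methyl-5-(triisopropylsilyloxy)phenyl]prop-2-en-1-yl benzoate, via aryl trimethylsilyl ether 14 (not isolated)
Conditions: TMSOTf, 2,2′-bipyridyl, CH3CN, 0 °C → rt; then H2O, rt
Reagents that add atoms: none
Why: Chemoselective cleavage of an aromatic MOM ether by a silyl triflate buffered with 2,2′-bipyridyl: the aryl oxygen passes to silicon (14) while the methoxymethyl unit is held as an N-alkylbipyridinium triflate, and water then hydrolyses both under non-protic, near-neutral conditions that should leave the benzoate, the aryl TIPS ether and the 1,1-disubstituted alkene untouched.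

Step 8
Reactants: 15 2-[2-hydroxy-4-methyl-5-(triisopropylsilyloxy)phenyl]prop-2-en-1-yl benzoate
Product: 16 2-[4-methyl-2-(2-methylpropanoyloxy)-5-(triisopropylsilyloxy)phenyl]prop-2-en-1-yl benzoate
Conditions: i-PrCOCl, Et3N, DMAP (cat.), CH2Cl2, 0 °C
Reagents that add atoms: isobutyryl chloride (2-methylpropanoyl chloride), CC(C)C(Cl)=O
Why: DMAP-catalysed O-acylation of a phenol with an acid chloride, which at 0 °C should outrun any attack of the phenoxide on the allylic benzoate carbon.

Step 9
Reactants: 16 2-[4-methyl-2-(2-methylpropanoyloxy)-5-(triisopropylsilyloxy)phenyl]prop-2-en-1-yl benzoate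
Product: 17 2-[5-hydroxy-4-methyl-2-(2-methylpropanoyloxy)phenyl]prop-2-en-1-yl benzoate (CNP0245407.0)
Conditions: KHF2, MeOH–THF, rt
Reagents that add atoms: none
Why: Fluoride-mediated desilylation of an aryl silyl ether with the mildly acidic bifluoride salt, a method selective for phenolic silyl ethers in which no strongly basic fluoride or free phenoxide arises, so the aryl isobutyrate and the allylic benzoate should survive.

**Compound list**

1 | 2-methylhydroquinone (2-methylbenzene-1,4-diol) | Cc1cc(O)ccc1O | starting material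
2 | difluoroboron chelate of 1-(2,5-dihydroxy-4-methylphenyl)ethanone (2,2-difluoro-6-hydroxy-4,7-dimethyl-1,3,2-benzodioxaborinine, O→B dative form) | CC1=[O+][B-](F)(F)Oc2cc(C)c(O)cc21 | intermediate
3 | 1-(2,5-dihydroxy-4-methylphenyl)ethanone | CC(=O)c1cc(O)c(C)cc1O | intermediate
4 | 1-[2-hydroxy-4-methyl-5-(triisopropylsilyloxy)phenyl]ethanone | CC(=O)c1cc(O[Si](C(C)C)(C(C)C)C(C)C)c(C)cc1O | intermediate
5 | sodium 2-acetyl-5-methyl-4-(triisopropylsilyloxy)phenolate | CC(=O)c1cc(O[Si](C(C)C)(C(C)C)C(C)C)c(C)cc1[O-].[Na+] | intermediate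
6 | 1-[2-(methoxymethoxy)-4-methyl-5-(triisopropylsilyloxy)phenyl]ethanone | CC(=O)c1cc(O[Si](C(C)C)(C(C)C)C(C)C)c(C)cc1OCOC | intermediate
7 | 2,4,6-triisopropylbenzenesulfonyl hydrazide | CC(C)c1cc(C(C)C)c(S(=O)(=O)NN)c(C(C)C)c1 | starting material
8 | N′-{(1E)-1-[2-(methoxymethoxy)-4-methyl-5-(triisopropylsilyloxy)phenyl]ethylidene}-2,4,6-triisopropylbenzenesulfonohydrazide | C/C(=N\NS(=O)(=O)c1c(C(C)C)cc(C(C)C)cc1C(C)C)c1cc(O[Si](C(C)C)(C(C)C)C(C)C)c(C)cc1OCOC | intermediate
9 | formaldehyde | C=O | starting material
10 | C,N-dilithio derivative of hydrazone 8 (lithium on the former methyl carbon and on the sulfonamide nitrogen) | [Li]C/C(=N\N([Li])S(=O)(=O)c1c(C(C)C)cc(C(C)C)cc1C(C)C)c1cc(O[Si](C(C)C)(C(C)C)C(C)C)c(C)cc1OCOC | intermediate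
11 | {1-[2-(methoxymethoxy)-4-methyl-5-(triisopropylsilyloxy)phenyl]ethenyl}lithium | [Li]C(=C)c1cc(O[Si](C(C)C)(C(C)C)C(C)C)c(C)cc1OCOC | intermediate
12 | 2-[2-(methoxymethoxy)-4-methyl-5-(triisopropylsilyloxy)phenyl]prop-2-en-1-ol | C=C(CO)c1cc(O[Si](C(C)C)(C(C)C)C(C)C)c(C)cc1OCOC | intermediate
13 | 2-[2-(methoxymethoxy)-4-methyl-5-(triisopropylsilyloxy)phenyl]prop-2-en-1-yl benzoate | C=C(COC(=O)c1ccccc1)c1cc(O[Si](C(C)C)(C(C)C)C(C)C)c(C)cc1OCOC | intermediate
14 | 2-[4-methyl-5-(triisopropylsilyloxy)-2-(trimethylsilyloxy)phenyl]prop-2-en-1-yl benzoate | C=C(COC(=O)c1ccccc1)c1cc(O[Si](C(C)C)(C(C)C)C(C)C)c(C)cc1O[Si](C)(C)C | intermediate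
15 | 2-[2-hydroxy-4-methyl-5-(triisopropylsilyloxy)phenyl]prop-2-en-1-yl benzoate | C=C(COC(=O)c1ccccc1)c1cc(O[Si](C(C)C)(C(C)C)C(C)C)c(C)cc1O | intermediate
16 | 2-[4-methyl-2-(2-methylpropanoyloxy)-5-(triisopropylsilyloxy)phenyl]prop-2-en-1-yl benzoate | C=C(COC(=O)c1ccccc1)c1cc(O[Si](C(C)C)(C(C)C)C(C)C)c(C)cc1OC(=O)C(C)C | intermediate
17 | 2-[5-hydroxy-4-methyl-2-(2-methylpropanoyloxy)phenyl]prop-2-en-1-yl benzoate (CNP0245407.0) | C=C(COC(=O)c1ccccc1)c1cc(O)c(C)cc1OC(=O)C(C)C | target

**Summary**

Total step count: 9. Longest linear sequence: 9 steps, from 1 to 17.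

Steps most likely to fail:

Step 5. The vinyllithium may be protonated (by solvent or by unreacted hydrazone) to the plain 1-arylethene before it meets formaldehyde, formaldehyde may repolymerise before reacting, or lithiation may stray onto the ring. The fallback sets out from ketone 6. KN(SiMe3)2 and PhNTf2 in THF at −78 °C should give the enol triflate 1-[2-(methoxymethoxy)-4-methyl-5-(triisopropylsilyloxy)phenyl]ethenyl trifluoromethanesulfonate F1. A Stille coupling of this triflate with (tributylstannyl)methanol (Pd(PPh3)4 as the zerovalent palladium catalyst, LiCl, dioxane, 90 °C) should then deliver allylic alcohol 12, where the route is rejoined; steps 4 and 5 are not needed in that case.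

Step 7. The silyl triflate may attack or ionise the allylic benzoate, the transferred methoxymethyl unit may alkylate the electron-rich alkene, or the freed ortho-phenol may displace benzoate and close a five-membered cyclic ether. The fallback sets out from alcohol 12, before any benzoate exists. Thiol-assisted Lewis-acid cleavage of the MOM ether (ZnBr2, n-PrSH, CH2Cl2, 0 °C) should give the diol 2-[2-hydroxy-4-methyl-5-(triisopropylsilyloxy)phenyl]prop-2-en-1-ol F2. Phase-transfer Schotten–Baumann acylation (isobutyryl chloride, aq. NaOH, Bu4NHSO4, CH2Cl2, 0 °C), in which only the phenoxide reacts, should give 2-(3-hydroxyprop-1-en-2-yl)-5-methyl-4-(triisopropylsilyloxy)phenyl 2-methylpropanoate F3. Benzoylation of the primary alcohol (BzCl, pyridine, CH2Cl2, 0 °C) then reaches diester 16, where the route is rejoined.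

Step 9. The aryl isobutyrate may be lost by methanolysis or fluoride-assisted cleavage, or be passed on to the newly released phenol, while the hindered Si–O bond is still being broken. The fallback sets out from benzoate 13 and removes the silyl group before any aryl ester exists.
- Bu4NF in THF at 0 °C should give 2-[5-hydroxy-2-(methoxymethoxy)-4-methylphenyl]prop-2-en-1-yl benzoate F4.
- 2,2,2-Trichloroethyl chloroformate and pyridine in CH2Cl2 should give the mixed carbonate 2-{2-(methoxymethoxy)-4-methyl-5-[(2,2,2-trichloroethoxy)carbonyloxy]phenyl}prop-2-en-1-yl benzoate F5.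
- The conditions of step 7 should give, through the aryl silyl ether 2-{4-methyl-5-[(2,2,2-trichloroethoxy)carbonyloxy]-2-(trimethylsilyloxy)phenyl}prop-2-en-1-yl benzoate F6 (not isolated), the phenol 2-{2-hydroxy-4-methyl-5-[(2,2,2-trichloroethoxy)carbonyloxy]phenyl}prop-2-en-1-yl benzoate F7.
- The conditions of step 8 should give 2-{4-methyl-2-(2-methylpropanoyloxy)-5-[(2,2,2-trichloroethoxy)carbonyloxy]phenyl}prop-2-en-1-yl benzoate F8.
- Zn dust in AcOH–THF at room temperature removes the trichloroethyl carbonate by reductive fragmentation, under conditions harmless to both esters and to the alkene, and should reach target 17.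

**Further compounds**

F1 | step 5 | 1-[2-(methoxymethoxy)-4-methyl-5-(triisopropylsilyloxy)phenyl]ethenyl trifluoromethanesulfonate | C=C(OS(=O)(=O)C(F)(F)F)c1cc(O[Si](C(C)C)(C(C)C)C(C)C)c(C)cc1OCOC
F2 | step 7 | 2-[2-hydroxy-4-methyl-5-(triisopropylsilyloxy)phenyl]prop-2-en-1-ol | C=C(CO)c1cc(O[Si](C(C)C)(C(C)C)C(C)C)c(C)cc1O
F3 | step 7 | 2-(3-hydroxyprop-1-en-2-yl)-5-methyl-4-(triisopropylsilyloxy)phenyl 2-methylpropanoate | C=C(CO)c1cc(O[Si](C(C)C)(C(C)C)C(C)C)c(C)cc1OC(=O)C(C)C
F4 | step 9 | 2-[5-hydroxy-2-(methoxymethoxy)-4-methylphenyl]prop-2-en-1-yl benzoate | C=C(COC(=O)c1ccccc1)c1cc(O)c(C)cc1OCOC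
F5 | step 9 | 2-{2-(methoxymethoxy)-4-methyl-5-[(2,2,2-trichloroethoxy)carbonyloxy]phenyl}prop-2-en-1-yl benzoate | C=C(COC(=O)c1ccccc1)c1cc(OC(=O)OCC(Cl)(Cl)Cl)c(C)cc1OCOC
F6 | step 9 | 2-{4-methyl-5-[(2,2,2-trichloroethoxy)carbonyloxy]-2-(trimethylsilyloxy)phenyl}prop-2-en-1-yl benzoate | C=C(COC(=O)c1ccccc1)c1cc(OC(=O)OCC(Cl)(Cl)Cl)c(C)cc1O[Si](C)(C)C
F7 | step 9 | 2-{2-hydroxy-4-methyl-5-[(2,2,2-trichloroethoxy)carbonyloxy]phenyl}prop-2-en-1-yl benzoate | C=C(COC(=O)c1ccccc1)c1cc(OC(=O)OCC(Cl)(Cl)Cl)c(C)cc1O
F8 | step 9 | 2-{4-methyl-2-(2-methylpropanoyloxy)-5-[(2,2,2-trichloroethoxy)carbonyloxy]phenyl}prop-2-en-1-yl benzoate | C=C(COC(=O)c1ccccc1)c1cc(OC(=O)OCC(Cl)(Cl)Cl)c(C)cc1OC(=O)C(C)C
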